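**Retrosynthetic overview**

1. The C8 formyl group is unmasked last from a C8 CH2OMe group (DDQ). Before that, the hexadecanoyl chain is cut between C5 and C6 of the acyl chain, giving the 5-bromopentanoate of the complete chroman core and undec-1-ene (as its 9-BBN adduct), joined by a Pd-catalysed alkyl–alkyl Suzuki–Miyaura coupling.
2. Enabling feature: C2–C16 of the acyl chain is an unbranched, heteroatom-free run of CH2 groups. C5 is a primary carbon four carbons from ester C1 (a δ-bromo ester with no elimination or lactonisation path), and C6 is the terminus of an n-undecyl unit made by anti-Markovnikov hydroboration. The molecule has no other C–halogen bond, and with C8 held as CH2OMe the O1 phenoxide is a poor leaving group, so the O1–C2 bond resists retro-oxa-Michael cleavage under the basic coupling.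
3. The enone arm CH2C(=O)CH=CMe2 comes from a CH2CO2Me arm through a Weinreb amide and (2-methylprop-1-enyl)magnesium bromide.
4. Ring order: the benzene ring is bought. The only ring formed is the dihydropyran ring of the chroman (O1–C2–C3–C4–C4a–C8a), closed together with the C2 (S) centre and the acetate arm by an enantioselective Pd(II) domino Wacker/carbonylation of a 2-(3-methylbut-3-enyl)phenol.
5. Arene: 4-bromo-3,5-dimethoxybenzyl alcohol is alkylated at C4 (Negishi), mono-demethylated (equivalent OMe groups), ortho-formylated (Mg-mediated), then reduced and methyl-etherified to install the masked C8 carbon.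

Key step: step 11

Remark: the chroman stereocentre is (S) (O1 > CH2C(=O) > C3 > CH3). The chiral ligand (S,S)-Bn-BOXAX, 2,2'-bis[(4S)-4-benzyl-4,5-dihydrooxazol-2-yl]-1,1'-binaphthyl, is a known compound used in catalytic amount and is not counted as a starting material.

**Route**

Step 1
Reactants: 1 (4-bromo-3,5-dimethoxyphenyl)methanol
Product: 2 [(4-bromo-3,5-dimethoxyphenyl)methoxy]tri(propan-2-yl)silane
Conditions: TIPSCl, imidazole, DMF, rt
Reagents that add atoms: chlorotri(propan-2-yl)silane, CC(C)[Si](Cl)(C(C)C)C(C)C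
Why: Silyl ether formation at the primary benzylic alcohol gives a bulky, non-directing protecting group that should tolerate the organozinc, thiolate, Grignard and Pd(II) conditions that follow.

Step 2
Reactants: 2 [(4-bromo-3,5-dimethoxyphenyl)methoxy]tri(propan-2-yl)silane; 3 4-bromo-2-methylbut-1-ene
Product: 5 {[3,5-dimethoxy-4-(3-methylbut-3-en-1-yl)phenyl]methoxy}tri(propan-2-yl)silane, via homoallylzinc bromide 4 (not isolated)
Conditions: 3, Zn, LiCl, THF, 50 °C; then 2, Pd(OAc)2 (2 mol%), SPhos (4 mol%), THF, 50 °C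
Reagents that add atoms: none
Why: Negishi coupling, in which LiCl-assisted zinc insertion gives a primary alkylzinc and a Pd/SPhos catalyst should couple it with the doubly ortho-substituted, electron-rich aryl bromide faster than β-hydride elimination.

Step 3
Reactants: 5 {[3,5-dimethoxy-4-(3-methylbut-3-en-1-yl)phenyl]methoxy}tri(propan-2-yl)silane
Product: 6 3-methoxy-2-(3-methylbut-3-en-1-yl)-5-({[tri(propan-2-yl)silyl]oxy}methyl)phenol
Conditions: NaSEt, DMF, 120 °C; aq. HCl work-up
Reagents that add atoms: none
Why: Thiolate SN2 O-demethylation, in which the two methoxy groups are equivalent by the mirror plane through C1 and C4 of the arene so that either cleavage gives the same phenol, and the phenoxide formed should suppress a second demethylation.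

Step 4
Reactants: 6 3-methoxy-2-(3-methylbut-3-en-1-yl)-5-({[tri(propan-2-yl)silyl]oxy}methyl)phenol
Product: 7 2-hydroxy-4-methoxy-3-(3-methylbut-3-en-1-yl)-6-({[tri(propan-2-yl)silyl]oxy}methyl)benzaldehyde
Conditions: MgCl2, Et3N, (CH2O)n, THF, reflux
Reagents that add atoms: paraformaldehyde (as formaldehyde), C=O
Why: Magnesium-mediated ortho-formylation of phenols, in which the magnesium phenoxide delivers formaldehyde through a six-membered chelate to the only free ortho position (the para position is not attacked) and a second formaldehyde oxidises the salicyl alkoxide to the aldehyde by hydride transfer.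

Step 5
Reactants: 7 2-hydroxy-4-methoxy-3-(3-methylbut-3-en-1-yl)-6-({[tri(propan-2-yl)silyl]oxy}methyl)benzaldehyde
Product: 9 5-methoxy-2-(methoxymethyl)-6-(3-methylbut-3-en-1-yl)-3-({[tri(propan-2-yl)silyl]oxy}methyl)phenol, via salicyl alcohol 8 (not isolated)
Conditions: NaBH4, MeOH, 0 °C; then AcOH, PPTS (cat.), MeOH, 40 °C
Reagents that add atoms: methanol, CO
Why: Borohydride reduction followed by acid-catalysed solvolytic etherification, in which the new benzylic alcohol (ortho to OH, para to OMe) ionises under mild acid to an o-quinone-methide-type cation that solvent methanol captures, whereas the silyloxymethyl carbon is meta to both oxygens and should not ionise.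

Step 6
Reactants: 9 5-methoxy-2-(methoxymethyl)-6-(3-methylbut-3-en-1-yl)-3-({[tri(propan-2-yl)silyl]oxy}methyl)phenol
Product: 10 methyl 2-[(2S)-5-methoxy-8-(methoxymethyl)-2-methyl-7-({[tri(propan-2-yl)silyl]oxy}methyl)-3,4-dihydro-2H-chromen-2-yl]acetate
Conditions: Pd(OCOCF3)2 (5 mol%), (S,S)-Bn-BOXAX (20 mol%), p-benzoquinone (4 equiv), CO (1 atm), MeOH, rt
Reagents that add atoms: carbon monoxide, [C-]#[O+]; methanol, CO
Why: Enantioselective domino Wacker/carbonylation/methoxylation, in which 6-exo-trig oxypalladation of the 1,1-disubstituted alkene by the phenol closes the chroman and sets quaternary C2, the resulting alkyl-Pd has no β-hydrogen and inserts CO before methanolysis, benzoquinone reoxidises Pd(0), and the C2-symmetric bis(oxazoline) ligand controls the alkene face (the antipodal ligand would be used if the sense of induction proved opposite to that expected from closely related 2-(3-methylbut-3-enyl)phenols).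

Step 7
Reactants: 10 methyl 2-[(2S)-5-methoxy-8-(methoxymethyl)-2-methyl-7-({[tri(propan-2-yl)silyl]oxy}methyl)-3,4-dihydro-2H-chromen-2-yl]acetate
Product: 11 N-methoxy-2-[(2S)-5-methoxy-8-(methoxymethyl)-2-methyl-7-({[tri(propan-2-yl)silyl]oxy}methyl)-3,4-dihydro-2H-chromen-2-yl]-N-methylacetamide
Conditions: MeNH(OMe)·HCl, i-PrMgCl, THF, −20 → 0 °C
Reagents that add atoms: N,O-dimethylhydroxylamine hydrochloride, CNOC.Cl
Why: Weinreb amide formation by aminolysis of the methyl ester with the chloromagnesium amide, which is nucleophilic but only weakly basic, so the β-aryloxy ester should not be enolised and the O1–C2 bond should not be eliminated.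

Step 8
Reactants: 11 N-methoxy-2-[(2S)-5-methoxy-8-(methoxymethyl)-2-methyl-7-({[tri(propan-2-yl)silyl]oxy}methyl)-3,4-dihydro-2H-chromen-2-yl]-N-methylacetamide; 12 (2-methylprop-1-en-1-yl)magnesium bromide
Product: 13 1-[(2S)-5-methoxy-8-(methoxymethyl)-2-methyl-7-({[tri(propan-2-yl)silyl]oxy}methyl)-3,4-dihydro-2H-chromen-2-yl]-4-methylpent-3-en-2-one
Conditions: THF, 0 °C; cold aq. NH4Cl
Reagents that add atoms: none
Why: Weinreb ketone synthesis, in which the alkenyl Grignard reagent adds once to give a stable five-membered magnesium chelate that collapses to the enone only on the cold quench, so neither over-addition nor base-induced retro-oxa-Michael opening of the chroman is expected.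

Step 9
Reactants: 13 1-[(2S)-5-methoxy-8-(methoxymethyl)-2-methyl-7-({[tri(propan-2-yl)silyl]oxy}methyl)-3,4-dihydro-2H-chromen-2-yl]-4-methylpent-3-en-2-one
Product: 14 1-[(2S)-7-(hydroxymethyl)-5-methoxy-8-(methoxymethyl)-2-methyl-3,4-dihydro-2H-chromen-2-yl]-4-methylpent-3-en-2-one
Conditions: TBAF, AcOH (1:1), THF, 0 °C → rt
Reagents that add atoms: none
Why: Fluoride-mediated silyl ether cleavage, buffered with acetic acid so that the β-aryloxy ketone is not exposed to basic fluoride or alkoxide.

Step 10
Reactants: 14 1-[(2S)-7-(hydroxymethyl)-5-methoxy-8-(methoxymethyl)-2-methyl-3,4-dihydro-2H-chromen-2-yl]-4-methylpent-3-en-2-one; 15 5-bromopentanoyl chloride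
Product: 16 [(2S)-5-methoxy-8-(methoxymethyl)-2-methyl-2-(4-methyl-2-oxopent-3-en-1-yl)-3,4-dihydro-2H-chromen-7-yl]methyl 5-bromopentanoate
Conditions: pyridine, CH2Cl2, 0 °C
Reagents that add atoms: none
Why: O-acylation of the only free hydroxyl group with an acid chloride, made unambiguous because the C8 carbon is still a methyl ether and no hydroxy-aldehyde/lactol equilibrium exists.

Step 11
Reactants: 16 [(2S)-5-methoxy-8-(methoxymethyl)-2-methyl-2-(4-methyl-2-oxopent-3-en-1-yl)-3,4-dihydro-2H-chromen-7-yl]methyl 5-bromopentanoate; 17 undec-1-ene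
Product: 19 [(2S)-5-methoxy-8-(methoxymethyl)-2-methyl-2-(4-methyl-2-oxopent-3-en-1-yl)-3,4-dihydro-2H-chromen-7-yl]methyl hexadecanoate, via B-undecyl-9-BBN 18 (not isolated)
Conditions: 17 (1.5 equiv), 9-BBN (1.4 equiv B–H), THF, rt; then 16, Pd(OAc)2 (4 mol%), PCy3 (8 mol%), K3PO4·H2O, THF, rt
Reagents that add atoms: none
Why: Anti-Markovnikov hydroboration of 17 gives the primary borane 18; Pd(0)/PCy3 then inserts into the primary C5–Br bond of 16 by an SN2-type oxidative addition, the hydroxide-activated borate transfers its primary undecyl group to palladium, and reductive elimination forms the C5–C6 bond of the acyl chain. The closest known reaction type is the room-temperature Pd/PCy3-catalysed alkyl–alkyl Suzuki–Miyaura coupling of primary alkyl bromides bearing β-hydrogens with B-alkyl-9-BBN reagents. No ring is closed and no stereocentre is created; the C2 quaternary centre is remote from the reacting chain and should be untouched. Chemoselectivity is needed at three points: oxidative addition only at C–Br (16 has no other carbon–halogen bond, and its benzylic ester and ether C–O bonds should be inert to this catalyst at room temperature), reductive elimination faster than β-hydride elimination (the bulky, electron-rich PCy3), and no reduction or alkylation of the ketone (all B–H is consumed by the excess of 17, and the β,β-disubstituted enone is a poor acceptor). Stereochemical integrity requires that the mild heterogeneous base does not trigger retro-oxa-Michael cleavage of O1–C2, which is why C8 is carried as CH2OMe: without the formyl group the O1 phenoxide is a poor leaving group.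

Step 12
Reactants: 19 [(2S)-5-methoxy-8-(methoxymethyl)-2-methyl-2-(4-methyl-2-oxopent-3-en-1-yl)-3,4-dihydro-2H-chromen-7-yl]methyl hexadecanoate
Product: 20 [(2S)-8-formyl-5-methoxy-2-methyl-2-(4-methyl-2-oxopent-3-en-1-yl)-3,4-dihydro-2H-chromen-7-yl]methyl hexadecanoate
Conditions: DDQ, CH2Cl2/pH 7 buffer, 0 °C → rt
Reagents that add atoms: water, O
Why: Oxidative cleavage of an electron-rich benzylic ether (the mechanism of DMB/PMB ether removal), in which DDQ abstracts hydride from the C8 α-methoxy benzylic C–H (ortho to O1, para to the 5-OMe), water adds to the oxocarbenium ion and the hemiacetal loses methanol to give the aldehyde, while the C7 acyloxymethyl group (meta to both oxygens) and the chroman C4–H (no α-oxygen) are much less hydridic and the new formyl group deactivates the ring toward further oxidation.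

**Compound list**

1 | (4-bromo-3,5-dimethoxyphenyl)methanol | OCc1cc(OC)c(Br)c(OC)c1 | starting material
2 | [(4-bromo-3,5-dimethoxyphenyl)methoxy]tri(propan-2-yl)silane | COc1cc(CO[Si](C(C)C)(C(C)C)C(C)C)cc(OC)c1Br | intermediate
3 | 4-bromo-2-methylbut-1-ene | C=C(C)CCBr | starting material
4 | (3-methylbut-3-en-1-yl)zinc bromide (LiCl complex, not isolated) | C=C(C)CC[Zn]Br | intermediate
5 | {[3,5-dimethoxy-4-(3-methylbut-3-en-1-yl)phenyl]methoxy}tri(propan-2-yl)silane | COc1cc(CO[Si](C(C)C)(C(C)C)C(C)C)cc(OC)c1CCC(C)=C | intermediate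
6 | 3-methoxy-2-(3-methylbut-3-en-1-yl)-5-({[tri(propan-2-yl)silyl]oxy}methyl)phenol | COc1cc(CO[Si](C(C)C)(C(C)C)C(C)C)cc(O)c1CCC(C)=C | intermediate
7 | 2-hydroxy-4-methoxy-3-(3-methylbut-3-en-1-yl)-6-({[tri(propan-2-yl)silyl]oxy}methyl)benzaldehyde | COc1cc(CO[Si](C(C)C)(C(C)C)C(C)C)c(C=O)c(O)c1CCC(C)=C | intermediate
8 | 2-(hydroxymethyl)-5-methoxy-6-(3-methylbut-3-en-1-yl)-3-({[tri(propan-2-yl)silyl]oxy}methyl)phenol (not isolated) | COc1cc(CO[Si](C(C)C)(C(C)C)C(C)C)c(CO)c(O)c1CCC(C)=C | intermediate
9 | 5-methoxy-2-(methoxymethyl)-6-(3-methylbut-3-en-1-yl)-3-({[tri(propan-2-yl)silyl]oxy}methyl)phenol | COc1cc(CO[Si](C(C)C)(C(C)C)C(C)C)c(COC)c(O)c1CCC(C)=C | intermediate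
10 | methyl 2-[(2S)-5-methoxy-8-(methoxymethyl)-2-methyl-7-({[tri(propan-2-yl)silyl]oxy}methyl)-3,4-dihydro-2H-chromen-2-yl]acetate | CC(C)[Si](C(C)C)(C(C)C)OCc1cc(OC)c2c(c1COC)O[C@](C)(CC(=O)OC)CC2 | intermediate
11 | N-methoxy-2-[(2S)-5-methoxy-8-(methoxymethyl)-2-methyl-7-({[tri(propan-2-yl)silyl]oxy}methyl)-3,4-dihydro-2H-chromen-2-yl]-N-methylacetamide | CC(C)[Si](C(C)C)(C(C)C)OCc1cc(OC)c2c(c1COC)O[C@](C)(CC(=O)N(C)OC)CC2 | intermediate
12 | (2-methylprop-1-en-1-yl)magnesium bromide | CC(C)=C[Mg]Br | starting material
13 | 1-[(2S)-5-methoxy-8-(methoxymethyl)-2-methyl-7-({[tri(propan-2-yl)silyl]oxy}methyl)-3,4-dihydro-2H-chromen-2-yl]-4-methylpent-3-en-2-one | CC(C)[Si](C(C)C)(C(C)C)OCc1cc(OC)c2c(c1COC)O[C@](C)(CC(=O)C=C(C)C)CC2 | intermediate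
14 | 1-[(2S)-7-(hydroxymethyl)-5-methoxy-8-(methoxymethyl)-2-methyl-3,4-dihydro-2H-chromen-2-yl]-4-methylpent-3-en-2-one | OCc1cc(OC)c2c(c1COC)O[C@](C)(CC(=O)C=C(C)C)CC2 | intermediate
15 | 5-bromopentanoyl chloride | O=C(Cl)CCCCBr | starting material
16 | [(2S)-5-methoxy-8-(methoxymethyl)-2-methyl-2-(4-methyl-2-oxopent-3-en-1-yl)-3,4-dihydro-2H-chromen-7-yl]methyl 5-bromopentanoate | BrCCCCC(=O)OCc1cc(OC)c2c(c1COC)O[C@](C)(CC(=O)C=C(C)C)CC2 | intermediate
17 | undec-1-ene | C=CCCCCCCCCC | starting material
18 | 9-undecyl-9-borabicyclo[3.3.1]nonane (not isolated) | CCCCCCCCCCCB1C2CCCC1CCC2 | intermediate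
19 | [(2S)-5-methoxy-8-(methoxymethyl)-2-methyl-2-(4-methyl-2-oxopent-3-en-1-yl)-3,4-dihydro-2H-chromen-7-yl]methyl hexadecanoate | CCCCCCCCCCCCCCCC(=O)OCc1cc(OC)c2c(c1COC)O[C@](C)(CC(=O)C=C(C)C)CC2 | intermediate
20 | [(2S)-8-formyl-5-methoxy-2-methyl-2-(4-methyl-2-oxopent-3-en-1-yl)-3,4-dihydro-2H-chromen-7-yl]methyl hexadecanoate | CCCCCCCCCCCCCCCC(=O)OCc1cc(OC)c2c(c1C=O)O[C@](C)(CC(=O)C=C(C)C)CC2 | target

**Step count and risks**

Total step count: 12. Longest linear sequence: 12 steps (from 1 to 20).

Steps most likely to fail: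

Step 11. The alkyl-palladium intermediate may undergo β-hydride elimination instead of coupling, or the basic medium may open the chroman by retro-oxa-Michael cleavage and erode the enantiomeric purity at C2. The fallback sets out from 14 and comes back at 19, and forms the same C5–C6 bond under neutral conditions at the alkene oxidation level. Alcohol 14 would be acylated with hex-5-enoyl chloride (pyridine, CH2Cl2, 0 °C) to the hex-5-enoate ester F1. Cross-metathesis of F1 with excess dodec-1-ene ((H2IMes)(PCy3)Cl2Ru=CHPh, CH2Cl2, 40 °C; the trisubstituted enone should not take part) would give the hexadec-5-enoate F2 as an E/Z mixture. Its disubstituted alkene would then be saturated selectively with H2 and RhCl(PPh3)3 (benzene, rt), which should leave the trisubstituted conjugated enone and the benzylic C–O bonds alone, to give 19.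

Step 6. Facial selectivity in the oxypalladation may be poor with the additional ortho-methoxymethyl group on the phenol. The fallback sets out from 9 and comes back at 10. The same domino Wacker/carbonylation would be run with an achiral ligand (Pd(OCOCF3)2, 2,2'-bipyridine, p-benzoquinone, CO, MeOH) to give the racemic ester F3, which would be resolved by preparative chromatography on a chiral stationary phase. The (S)-enantiomer is 10; the (R)-enantiomer F4 is set aside.

Step 8. The Grignard reagent may deprotonate α to the amide carbonyl, followed by β-elimination of the aryloxide (ring opening at O1–C2), or addition to the neopentyl-type amide may be incomplete. The fallback sets out from 10 and comes back at 13. Ester 10 would be reduced with DIBAL-H (CH2Cl2, −78 °C) to the aldehyde F5, to which 12 adds rapidly at −78 °C to give the allylic alcohol F6 as a mixture of carbinol epimers. Oxidation of the allylic alcohol with MnO2 (CH2Cl2, rt) would give 13.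

**Further compounds**

F1 | step 11 | [(2S)-5-methoxy-8-(methoxymethyl)-2-methyl-2-(4-methyl-2-oxopent-3-en-1-yl)-3,4-dihydro-2H-chromen-7-yl]methyl hex-5-enoate | C=CCCCC(=O)OCc1cc(OC)c2c(c1COC)O[C@](C)(CC(=O)C=C(C)C)CC2
F2 | step 11 | [(2S)-5-methoxy-8-(methoxymethyl)-2-methyl-2-(4-methyl-2-oxopent-3-en-1-yl)-3,4-dihydro-2H-chromen-7-yl]methyl hexadec-5-enoate (E/Z mixture) | CCCCCCCCCCC=CCCCC(=O)OCc1cc(OC)c2c(c1COC)O[C@](C)(CC(=O)C=C(C)C)CC2
F3 | step 6 | racemic methyl 2-[5-methoxy-8-(methoxymethyl)-2-methyl-7-({[tri(propan-2-yl)silyl]oxy}methyl)-3,4-dihydro-2H-chromen-2-yl]acetate | COC(=O)CC1(C)CCc2c(OC)cc(CO[Si](C(C)C)(C(C)C)C(C)C)c(COC)c2O1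
F4 | step 6 | methyl 2-[(2R)-5-methoxy-8-(methoxymethyl)-2-methyl-7-({[tri(propan-2-yl)silyl]oxy}methyl)-3,4-dihydro-2H-chromen-2-yl]acetate | CC(C)[Si](C(C)C)(C(C)C)OCc1cc(OC)c2c(c1COC)O[C@@](C)(CC(=O)OC)CC2
F5 | step 8 | 2-[(2S)-5-methoxy-8-(methoxymethyl)-2-methyl-7-({[tri(propan-2-yl)silyl]oxy}methyl)-3,4-dihydro-2H-chromen-2-yl]acetaldehyde | CC(C)[Si](C(C)C)(C(C)C)OCc1cc(OC)c2c(c1COC)O[C@](C)(CC=O)CC2
F6 | step 8 | 1-[(2S)-5-methoxy-8-(methoxymethyl)-2-methyl-7-({[tri(propan-2-yl)silyl]oxy}methyl)-3,4-dihydro-2H-chromen-2-yl]-4-methylpent-3-en-2-ol (carbinol epimers) | CC(C)[Si](C(C)C)(C(C)C)OCc1cc(OC)c2c(c1COC)O[C@](C)(CC(O)C=C(C)C)CC2
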